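## Retrosynthetic overview

1. The pyran ring closes last. The tertiary cage alcohol condenses with the C-10 ketone of a dibenzoxepinone and loses water. C-10 carries ring B, and C-11 carries ring A (the prenylated ring) and the cage.
2. Key step: the C-10/C-11 bond closes the oxepine. The ring B aldehyde carbon reacts as an acyl anion with the ring A aryl cage ketone. The extra C-11 hydroxyl group is then removed reductively.
3. The keto aldehyde comes from a bromo diaryl ether (made by SNAr), lithiated and added once to a tricyclic cage lactone.
4. The cage lactone comes from an intramolecular [2+2] photocycloaddition of an (R)-butenolide. Cyclobutane and cyclopentane form together, and all four stereocentres derive from one carbinol centre.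
5. The butenolide comes from (R)-linalool and CO. Ring order: lactone, then cyclobutane with cyclopentane, then oxepine, then pyran. No configurationally labile 2H-pyran is passed.

Assumption: commercial (R)-(−)-linalool is taken as at least 95% ee; the O-bearing quaternary carbon of the target is (R), maps onto C3 of (R)-linalool, and its C–O bond is never broken.

## Route

Step 1
Reactants: 1 (R)-(−)-linalool, (3R)-3,7-dimethylocta-1,6-dien-3-ol
Product: 2 (5R)-5-methyl-5-(4-methylpent-3-en-1-yl)oxolan-2-ol (lactol, both anomers)
Conditions: Rh(acac)(CO)2 (0.5 mol %), PPh3 (5 mol %), CO/H2 (1:1, 20 bar), toluene, 60 °C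
Reagents that add atoms: carbon monoxide, [C-]#[O+]
Why: Rhodium-catalysed hydroformylation places the formyl group on the terminal vinyl carbon because the neighbouring carbon is quaternary (Keulemans rule), the trisubstituted alkene is inert, the linear aldehyde closes to the lactol, and the carbinol stereocentre is not touched.

Step 2
Reactants: 2 lactol
Product: 3 (5R)-5-methyl-5-(4-methylpent-3-en-1-yl)oxolan-2-one
Conditions: PhI(OAc)2 (1.2 equiv), TEMPO (10 mol %), CH2Cl2, rt
Reagents that add atoms: none
Why: Oxoammonium (TEMPO) oxidation turns the lactol into the lactone and leaves the side-chain alkene and the quaternary stereocentre untouched.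

Step 3
Reactants: 3 saturated lactone
Product: 5 (5R)-5-methyl-5-(4-methylpent-3-en-1-yl)furan-2(5H)-one, via phenylselanyl lactone 4 (not isolated)
Conditions: LDA, THF, −78 °C; PhSeBr; crude 4, NaIO4, THF–MeOH–H2O, 0 °C to rt
Reagents that add atoms: none
Why: Enolate selenenylation and selenoxide syn-elimination can give only the endocyclic butenolide, periodate does not epoxidise the side-chain alkene, and C5 carries no acidic hydrogen so its configuration is safe.

Step 4
Reactants: 5 (R)-butenolide
Product: 6 (1S,3R,6R,9R)-2,2,6-trimethyl-5-oxatricyclo[4.2.1.0(3,9)]nonan-4-one (cage lactone: gem-dimethylcyclobutane cis-fused to a cyclopentane and to the γ-lactone)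
Conditions: hν (300 nm), acetone (solvent and sensitiser, 5 mM), N2, rt
Reagents that add atoms: none
Why: In this intramolecular enone–alkene [2+2] photocycloaddition (rule of five, straight mode) the three-atom tether delivers the alkene only to the butenolide face that carries it and the lactone ring locks the alkene as cis, so the single (R) centre sets C1, C3 and C9 as the all-cis cage.

Step 5
Reactants: 7 4-bromobenzene-1,3-diol (4-bromoresorcinol)
Product: 8 4-bromo-6-(3-methylbut-2-en-1-yl)benzene-1,3-diol
Conditions: 2-methylbut-3-en-2-ol, BF3·OEt2 (30 mol %), 1,4-dioxane, rt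
Reagents that add atoms: 2-methylbut-3-en-2-ol, CC(C)(O)C=C
Why: Friedel–Crafts prenylation goes to C6, the only unhindered position activated by both hydroxyl groups, and a moderate yield (some chroman forms) is acceptable for a first step from bulk chemicals.

Step 6
Reactants: 9 2-fluoro-4-hydroxybenzaldehyde
Product: 10 2-fluoro-4-(methoxymethoxy)benzaldehyde
Conditions: MOMCl, iPr2NEt, CH2Cl2, 0 °C to rt
Reagents that add atoms: chloromethyl methyl ether (MOMCl), COCCl
Why: O-alkylation to the MOM acetal prevents a para-phenoxide from switching off the next substitution and gives a group that falls off under the final acid conditions.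

Step 7
Reactants: 8 bromo prenyl resorcinol (1.5 equiv); 10 MOM-protected fluoro aldehyde
Product: 11 2-[2-bromo-5-hydroxy-4-(3-methylbut-2-en-1-yl)phenoxy]-4-(methoxymethoxy)benzaldehyde
Conditions: K2CO3 (1.0 equiv), DMF, 80 °C
Reagents that add atoms: none
Why: In this SNAr on the ortho-formyl-activated fluoride one equivalent of base deprotonates mainly the more acidic hydroxyl group next to bromine, which is the one arylated (the minor isomer is removed by chromatography), and the bromine blocks the ring A carbon that could otherwise attack the aldehyde to give a xanthene.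

Step 8
Reactants: 11 bromo diaryl ether aldehyde; 6 cage lactone
Product: 14 2-{5-hydroxy-2-[(1R,2R,5S,7R)-2-hydroxy-2,6,6-trimethylbicyclo[3.2.0]heptane-7-carbonyl]-4-(3-methylbut-2-en-1-yl)phenoxy}-4-(methoxymethoxy)benzaldehyde, via amino alkoxide 12 (not isolated), via aryllithium 13 (not isolated)
Conditions: NaH, THF, 0 °C; LiN(Me)CH2CH2NMe2 (from the amine and n-BuLi), −20 °C; n-BuLi, −78 °C; 6, −78 to −40 °C; H2O
Reagents that add atoms: none
Why: The aldehyde is masked in the flask as an α-amino alkoxide, bromine–lithium exchange gives the aryllithium, a single addition to the lactone stops at the tetrahedral alkoxide, and the cage carbon next to the new ketone keeps its endo configuration because only this epimer can rest as the five-membered lactol.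

Step 9
Reactants: 14 keto aldehyde
Product: 15 3,11-dihydroxy-11-[(1R,2R,5S,7R)-2-hydroxy-2,6,6-trimethylbicyclo[3.2.0]heptan-7-yl]-7-(methoxymethoxy)-2-(3-methylbut-2-en-1-yl)dibenzo[b,f]oxepin-10(11H)-one (C-11 epimers, resting as the six-membered hemiketal)
Conditions: 3-benzyl-5-(2-hydroxyethyl)-4-methylthiazolium chloride (20 mol %), Et3N (1 equiv), t-BuOH–THF, 50 °C, Ar
Reagents that add atoms: none
Why: Proposed new method: the thiazol-2-ylidene turns the ring B aldehyde carbon into an acyl anion (Breslow intermediate) that attacks the ring A ketone carbon, joining two carbons that are both electrophilic by nature; the closest known reaction type is the carbene-catalysed intramolecular crossed aldehyde–ketone benzoin cyclisation to five- and six-membered α-ketols, extended here to a seven-membered ring because the diaryl ether holds both carbonyl groups in reach and the freed tertiary cage alcohol traps the new ketone as a hemiketal that pulls the reversible addition forward, while the new C-11 centre forms as a mixture that step 10 erases.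

Step 10
Reactants: 15 α-ketol
Product: 17 target hexacycle CNP0185814.1 (enol ether closed onto the cage alcohol; both phenols free), via hydroxy ketone 16 (not isolated)
Conditions: SmI2 (2.2 equiv), THF–MeOH, −78 °C; then HCl (1.25 M in MeOH, excess), 40 °C
Reagents that add atoms: none
Why: SmI2 reduction of an α-hetero-substituted ketone cleaves the benzylic C-11–O bond through a samarium enolate without any cation, and methanolic HCl then removes the MOM group and drives hemiketal formation and dehydration to the conjugated enol ether, so C-11 becomes sp2, the four cage centres stay untouched and the ortho-prenylphenol survives these mild acid conditions.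

## Compound list

1 | (R)-(−)-linalool, (3R)-3,7-dimethylocta-1,6-dien-3-ol | CC(C)=CCC[C@@](C)(O)C=C | starting material
2 | (5R)-5-methyl-5-(4-methylpent-3-en-1-yl)oxolan-2-ol | CC(C)=CCC[C@@]1(C)OC(O)CC1 | intermediate
3 | (5R)-5-methyl-5-(4-methylpent-3-en-1-yl)oxolan-2-one | CC(C)=CCC[C@@]1(C)OC(=O)CC1 | intermediate
4 | (5R)-5-methyl-5-(4-methylpent-3-en-1-yl)-3-(phenylselanyl)oxolan-2-one | CC(C)=CCC[C@@]1(C)OC(=O)C([Se]c2ccccc2)C1 | intermediate
5 | (5R)-5-methyl-5-(4-methylpent-3-en-1-yl)furan-2(5H)-one | CC(C)=CCC[C@@]1(C)OC(=O)C=C1 | intermediate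
6 | (1S,3R,6R,9R)-2,2,6-trimethyl-5-oxatricyclo[4.2.1.0(3,9)]nonan-4-one | O=C1[C@@H]2[C@H]3[C@H](CC[C@@]3(C)O1)C2(C)C | intermediate
7 | 4-bromobenzene-1,3-diol | Oc1ccc(Br)c(O)c1 | starting material
8 | 4-bromo-6-(3-methylbut-2-en-1-yl)benzene-1,3-diol | CC(C)=CCc1cc(Br)c(O)cc1O | intermediate
9 | 2-fluoro-4-hydroxybenzaldehyde | O=Cc1ccc(O)cc1F | starting material
10 | 2-fluoro-4-(methoxymethoxy)benzaldehyde | COCOc1ccc(C=O)c(F)c1 | intermediate
11 | 2-[2-bromo-5-hydroxy-4-(3-methylbut-2-en-1-yl)phenoxy]-4-(methoxymethoxy)benzaldehyde | CC(C)=CCc1cc(Br)c(Oc2cc(OCOC)ccc2C=O)cc1O | intermediate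
12 | sodium phenoxide and lithium α-amino alkoxide of 11 | CC(C)=CCc1cc(Br)c(Oc2cc(OCOC)ccc2C([O-])N(C)CCN(C)C)cc1[O-].[Li+].[Na+] | intermediate
13 | aryllithium formed from 12 by bromine–lithium exchange | CC(C)=CCc1cc([Li])c(Oc2cc(OCOC)ccc2C([O-])N(C)CCN(C)C)cc1[O-].[Li+].[Na+] | intermediate
14 | keto aldehyde (ring A aryl cage ketone, ring B aldehyde; cage as in 6; drawn in the open form) | CC(C)=CCc1cc(C(=O)[C@@H]2[C@H]3[C@H](CC[C@@]3(C)O)C2(C)C)c(Oc2cc(OCOC)ccc2C=O)cc1O | intermediate
15 | dibenzoxepinone α-ketol (C-11 epimers; cage as in 6; drawn in the open form) | CC(C)=CCc1cc2c(cc1O)Oc1cc(OCOC)ccc1C(=O)C2(O)[C@@H]1[C@H]3[C@H](CC[C@@]3(C)O)C1(C)C | intermediate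
16 | 11-cage-substituted dibenzoxepin-10(11H)-one with free tertiary alcohol (cage as in 6) | CC(C)=CCc1cc2c(cc1O)Oc1cc(OCOC)ccc1C(=O)C2[C@@H]1[C@H]3[C@H](CC[C@@]3(C)O)C1(C)C | intermediate
17 | CNP0185814.1 (cyclobutane CH on C-11: R; CH shared by three rings: R; cyclobutane/cyclopentane fusion CH: S; O-bearing quaternary carbon: R) | CC(C)=CCc1cc2c(cc1O)Oc1cc(O)ccc1C1=C2[C@@H]2[C@H]3[C@H](CC[C@@]3(C)O1)C2(C)C | target

## Step count and risks

Total steps: 10.

Longest linear sequence: 7 steps (1, 2, 3, 5, 6, 14, 15, 17).

**Step 9 (carbene-catalysed ring closure).** The ketone is electron-rich, hindered and largely masked as a lactol, and a seven-membered ring must form. The fallback sets out from 14 and comes back at 15. It replaces the polar acyl anion by a ketyl radical. SmI2 in THF with t-BuOH couples the aldehyde and the ketone reductively to the 10,11-dihydro-10,11-diol F1. SO3·pyridine, DMSO and Et3N then oxidise only the secondary benzylic alcohol and return the α-ketol 15.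

**Step 8 (one-flask masking, exchange and lactone addition).** Incomplete masking or enolisation of the hindered lactone would lower the yield. The fallback sets out from 11 and comes back at 14. The aldehyde is protected in a separate step with 1,2-bis(trimethylsilyloxy)ethane and catalytic TMSOTf at −78 °C to give the 1,3-dioxolane F2. NaH, then n-BuLi, then lactone 6 give the keto dioxolane F3. Pyridinium tosylate in wet acetone releases 14.

**Step 10 (C–O cleavage and final closure).** The α-ketol may stay locked as its hemiketal, or the aryl ketone may be over-reduced. The fallback sets out from 15 and comes back at 17. It uses the hemiketal form as a cyclic 1,2-diol. Low-valent titanium from TiCl3 and Zn–Cu couple in refluxing DME removes both oxygen atoms and gives the tetrasubstituted enol ether directly as the MOM ether of the target F4. Methanolic HCl at rt then frees the phenol.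

## Further compounds

F1 | step 9 | 10,11-dihydro-10,11-diol from reductive coupling of 14 | CC(C)=CCc1cc2c(cc1O)Oc1cc(OCOC)ccc1C(O)C2(O)[C@@H]1[C@H]3[C@H](CC[C@@]3(C)O)C1(C)C
F2 | step 8 | 1,3-dioxolane of 11 | CC(C)=CCc1cc(Br)c(Oc2cc(OCOC)ccc2C2OCCO2)cc1O
F3 | step 8 | keto dioxolane (14 with the aldehyde as 1,3-dioxolane) | CC(C)=CCc1cc(C(=O)[C@@H]2[C@H]3[C@H](CC[C@@]3(C)O)C2(C)C)c(Oc2cc(OCOC)ccc2C2OCCO2)cc1O
F4 | step 10 | ring B MOM ether of the target | CC(C)=CCc1cc2c(cc1O)Oc1cc(OCOC)ccc1C1=C2[C@@H]2[C@H]3[C@H](CC[C@@]3(C)O1)C2(C)C
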